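Numbering (elemane type): cyclohexane C5–C6–C7–C8–C9–C10; C10 carries methyl C14 and vinyl C1=C2, C5 carries C4(=C15H2)–C3H2OH, C7 carries C11(=C13H2)–C12O2H, O8 carries the acyl group C1'–C4' with methylene C5'.
Feature used: in this ring the secondary carbinol C6 lies next to C7, which bears the 1-carboxyvinyl unit C11–C13; this 2-(1-hydroxyalkyl)acrylate motif is what an aldehyde and a 2-(bromomethyl)enoate give on reductive allylation, so the ring is opened at C6–C7.
Cuts, in retrosynthetic order: O8–C1' (ester); C6–C7 (ring); C7–C11 and C13–Br (Morita–Baylis–Hillman, allylic bromination); C5–C10 (ester-enolate Claisen); C10–C14 and C1–C2 (carboalumination, hydroxymethylation); C9–C10 (epoxide alkynylation).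
Forward order: the chain C7–C8–C9–C10–C1–C2 is grown from a glycidyl ether, C5–C10 is joined by a [3,3] shift, the acrylate is attached at C7, the only carbocycle then closes at C6–C7, and the side-chain acid is esterified to O8 last.
Stereochemistry: C8 from (S)-glycidyl trityl ether; C5 and C10 together from a chair Claisen (E alkene, E(O) boron enolate) whose face is chosen by a chiral ligand on boron, because the remote C8 centre cannot bias it; C6 and C7 in the ring closure from the closed chromium chair and the C5, C8 and C10 substituents; C3' from (R)-3-hydroxy-γ-butyrolactone.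

Key step: step 17

Assumption: the (S,S)-configured boron controller is taken to favour the chair that leads to 5S,10R; should the rearrangement deliver the antipodal pair, its (R,R)-enantiomer is used in the same way.

**Acid partner (C3–C6, C15)**

Step 1
Reactants: 1 monomethyl itaconate (4-methoxy-2-methylidene-4-oxobutanoic acid)
Product: 3 methyl 3-(hydroxymethyl)but-3-enoate, via mixed carbonic anhydride 2 (not isolated)
Conditions: ClCO2Et, Et3N, THF, −10 °C; then NaBH4, THF/H2O, 0 °C
Reagents that add atoms: none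
Why: The conjugated acid is activated as a mixed carbonic anhydride and reduced by NaBH4 to the allylic alcohol (mixed-anhydride reduction), conditions under which the methyl ester and the 1,1-disubstituted alkene are not touched.

Step 2
Reactants: 3 methyl 3-(hydroxymethyl)but-3-enoate
Product: 4 methyl 3-{[(tert-butyldiphenylsilyl)oxy]methyl}but-3-enoate
Conditions: TBDPSCl, imidazole, CH2Cl2, 0 °C → rt (crude 3 used at once)
Reagents that add atoms: tert-butyl(chloro)diphenylsilane, CC(C)(C)[Si](Cl)(c1ccccc1)c1ccccc1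
Why: Standard silylation of a primary allylic alcohol, carried out on the crude alcohol so that it cannot lactonise onto the methyl ester.

Step 3
Reactants: 4 methyl 3-{[(tert-butyldiphenylsilyl)oxy]methyl}but-3-enoate
Product: 5 3-{[(tert-butyldiphenylsilyl)oxy]methyl}but-3-enoic acid
Conditions: LiOH·H2O, THF/H2O, 0 °C; 1 M HCl to pH 3
Reagents that add atoms: lithium hydroxide, [Li+].[OH-]
Why: Saponification at 0 °C should outrun base-induced migration of the β,γ-double bond into conjugation, and the TBDPS ether is stable to aqueous hydroxide.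

**Main chain**

Step 4
Reactants: 6 (S)-glycidyl trityl ether
Product: 7 (S)-1-(trityloxy)pent-4-yn-2-ol
Conditions: LiC≡CH·H2NCH2CH2NH2, DMSO, 0 °C → rt; H2O
Reagents that add atoms: lithium acetylide–ethylenediamine complex, [Li+].[C-]#C.NCCN
Why: The acetylide opens the epoxide by SN2 attack at the unsubstituted carbon (C9), so the carbinol centre C8 keeps the configuration of the glycidyl ether.

Step 5
Reactants: 7 (S)-1-(trityloxy)pent-4-yn-2-ol
Product: 8 (S)-pent-4-yne-1,2-diol
Conditions: p-TsOH·H2O (cat.), MeOH, rt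
Reagents that add atoms: none
Why: Acid-catalysed methanolysis of the trityl ether (SN1 detritylation) frees the primary hydroxyl without touching the alkyne or C8.

Step 6
Reactants: 8 (S)-pent-4-yne-1,2-diol
Product: 9 (S)-4,5-bis(triethylsilyloxy)pent-1-yne
Conditions: TESCl, imidazole, DMF, 0 °C → rt
Reagents that add atoms: chlorotriethylsilane, CC[Si](Cl)(CC)CC
Why: Exhaustive silylation gives a primary and a secondary triethylsilyl ether that are told apart later by oxidation (step 12) and by acid lability (step 19).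

Step 7
Reactants: 9 (S)-4,5-bis(triethylsilyloxy)pent-1-yne
Product: 11 (2E,5S)-3-methyl-5,6-bis(triethylsilyloxy)hex-2-en-1-ol, via alkenyldimethylalane 10 (not isolated)
Conditions: Me3Al, Cp2ZrCl2 (0.25 equiv), CH2Cl2, 0 °C → rt; then n-BuLi, −78 °C; (CH2O)n, THF, −78 °C → rt
Reagents that add atoms: trimethylaluminium, C[Al](C)C; formaldehyde (from paraformaldehyde), C=O
Why: Zirconium-catalysed syn-carboalumination (Negishi) adds methyl to C10 and aluminium to C1 with E geometry, and the derived aluminate is hydroxymethylated with retention, which fixes the (E)-trisubstituted allylic alcohol.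

Step 8
Reactants: 11 (2E,5S)-3-methyl-5,6-bis(triethylsilyloxy)hex-2-en-1-ol; 5 3-{[(tert-butyldiphenylsilyl)oxy]methyl}but-3-enoic acid
Product: 12 (2E,5S)-3-methyl-5,6-bis(triethylsilyloxy)hex-2-en-1-yl 3-{[(tert-butyldiphenylsilyl)oxy]methyl}but-3-enoate
Conditions: EDC·HCl, DMAP (0.1 equiv), CH2Cl2, 0 °C
Reagents that add atoms: none
Why: Carbodiimide esterification (Steglich) of an unhindered primary allylic alcohol, with low temperature and little DMAP to limit migration of the β,γ-double bond of the acid.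

Step 9
Reactants: 12 allylic ester
Product: 14 (2S,3R,5S)-2-{3-[(tert-butyldiphenylsilyl)oxy]prop-1-en-2-yl}-3-ethenyl-3-methyl-5,6-bis(triethylsilyloxy)hexanoic acid, via boron ketene acetal 13 (not isolated)
Conditions: (4S,5S)-2-bromo-1,3-bis{[3,5-bis(trifluoromethyl)phenyl]sulfonyl}-4,5-diphenyl-1,3,2-diazaborolidine (1.3 equiv, preformed), Et3N, toluene/hexane, −78 °C, then 4 °C; aqueous work-up
Reagents that add atoms: none
Why: The bromoborane and Et3N enolise the ester softly to the E(O) boron dienolate 13 (C4 cis to the allyloxy oxygen), whose [3,3] shift (Ireland–Claisen type) through a chair with the (E)-allyl unit joins C5 to C10 and gives the 5S*,10R* pair with the C10 vinyl group, while the C2-symmetric sulfonamide ligand on boron selects the chair face and so the absolute configuration 5S,10R.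

Step 10
Reactants: 14 Claisen acid
Product: 15 (2S,3R,5S)-2-{3-[(tert-butyldiphenylsilyl)oxy]prop-1-en-2-yl}-3-ethenyl-3-methyl-5,6-bis(triethylsilyloxy)hexan-1-ol
Conditions: LiAlH4, Et2O, 0 °C → rt
Reagents that add atoms: none
Why: LiAlH4 reduces the hindered acid to the primary alcohol through its carboxylate, so C5 is not epimerised, and silyl ethers and isolated alkenes are inert.

Step 11
Reactants: 15 C6 alcohol
Product: 16 4-methoxybenzyl ether of 15 at O6
Conditions: NaH, 4-MeOC6H4CH2Cl, Bu4NI (cat.), THF/DMF, 0 °C → rt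
Reagents that add atoms: 4-methoxybenzyl chloride, COc1ccc(CCl)cc1
Why: Williamson etherification gives a 4-methoxybenzyl ether that is orthogonal to every silyl ether and can later be removed under neutral oxidative conditions in the presence of an allylic bromide.

Step 12
Reactants: 16 O6 4-methoxybenzyl ether
Product: 18 (2S,4R,5S)-4-ethenyl-6-(4-methoxybenzyloxy)-4-methyl-5-{3-[(tert-butyldiphenylsilyl)oxy]prop-1-en-2-yl}-2-(triethylsilyloxy)hexanal, via primary alcohol 17 (not isolated)
Conditions: (COCl)2, DMSO, CH2Cl2, −78 → −40 °C; then Et3N, −78 °C → rt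
Reagents that add atoms: none
Why: Under Swern conditions a primary triethylsilyl ether is cleaved and the liberated alcohol oxidised in the same flask, whereas secondary triethylsilyl, TBDPS and 4-methoxybenzyl ethers survive, so the C7 aldehyde is unveiled in one operation without epimerising C8.

Step 13
Reactants: 18 C7 aldehyde; 19 allyl acrylate
Product: 20 allyl (4S,6R,7S)-6-ethenyl-3-hydroxy-8-(4-methoxybenzyloxy)-6-methyl-2-methylidene-7-{3-[(tert-butyldiphenylsilyl)oxy]prop-1-en-2-yl}-4-(triethylsilyloxy)octanoate (both C7 epimers, octanoate C3)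
Conditions: DABCO (1 equiv), 19 (neat, 10 equiv), rt, several days
Reagents that add atoms: none
Why: Morita–Baylis–Hillman reaction of an activated α-silyloxy aldehyde with the acrylate forms C7–C11, and the new carbinol C7 arises as an epimer mixture that does not matter because C7 becomes trigonal in step 14.

Step 14
Reactants: 20 Baylis–Hillman adduct
Product: 21 allyl (2Z,4S,6R,7S)-2-(bromomethyl)-6-ethenyl-8-(4-methoxybenzyloxy)-6-methyl-7-{3-[(tert-butyldiphenylsilyl)oxy]prop-1-en-2-yl}-4-(triethylsilyloxy)oct-2-enoate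
Conditions: NBS, Me2S, CH2Cl2, 0 °C → rt
Reagents that add atoms: N-bromosuccinimide, O=C1CCC(=O)N1Br
Why: The bromodimethylsulfonium reagent activates the hydroxyl and bromide enters at C13 with allylic transposition (SN2'), which should give from both C7 epimers the thermodynamically preferred (Z)-2-(bromomethyl)enoate with C8 trans to the ester.

Step 15
Reactants: 21 allylic bromide
Product: 22 allyl (2Z,4S,6R,7S)-2-(bromomethyl)-6-ethenyl-8-hydroxy-6-methyl-7-{3-[(tert-butyldiphenylsilyl)oxy]prop-1-en-2-yl}-4-(triethylsilyloxy)oct-2-enoate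
Conditions: DDQ, CH2Cl2/pH 7 buffer, 0 °C
Reagents that add atoms: none
Why: DDQ oxidises only the electron-rich benzyl ether (oxidative 4-methoxybenzyl cleavage) under buffered conditions that leave the allylic bromide, the allyl ester and the silyl ethers intact.

Step 16
Reactants: 22 C6 alcohol
Product: 23 allyl (2Z,4S,6R,7S)-2-(bromomethyl)-6-ethenyl-6-methyl-8-oxo-7-{3-[(tert-butyldiphenylsilyl)oxy]prop-1-en-2-yl}-4-(triethylsilyloxy)oct-2-enoate (open-chain C6 aldehyde)
Conditions: Dess–Martin periodinane, NaHCO3, CH2Cl2, 0 °C; used at once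
Reagents that add atoms: none
Why: Buffered Dess–Martin oxidation is neutral and fast, so the aldehyde should form without epimerisation or double-bond migration at the allylic α-carbon C5 and without touching the bromide.

Step 17
Reactants: 23 open-chain C6 aldehyde with (Z)-2-(bromomethyl)enoate terminus
Product: 25 cyclohexane with O6–H, O8–SiEt3, O3–TBDPS and allyl acrylate at C7 (5S,6S,7S,8S,10R), via allylchromium dichloride 24 (not isolated)
Conditions: CrCl2 (5 equiv), THF, rt, slow addition of 23 (final 0.005 M); pH 7 buffer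
Reagents that add atoms: none
Why: Two equivalents of CrCl2 (divalent chromium) reduce the allylic C13–Br bond to the trivalent allylchromium 24, in which C8 stays cis to the CH2–Cr carbon and trans to the ester; this adds through its γ-carbon C7 to the C6 aldehyde in a closed six-membered chair and moves the double bond to C11=C13 (intramolecular Nozaki–Hiyama allylation; closest known type: CrCl2-mediated cyclisation of ω-formyl 2-(bromomethyl)enoates to carbocyclic cis-hydroxy α-methylene esters). The cyclohexane closes in 6-exo-trig fashion on the carbonyl carbon. C7 is controlled by the enoate geometry and C6 by the chair: because C8 is axial in the chromium chair, the carbonyl oxygen becomes axial and C11 equatorial on the new ring, so O6 and the acrylate are cis. Of the two cis modes, the one giving the 6,7-bis-epimer would place O6, the C8 silyloxy group and the C10 methyl in a 1,3,5-triaxial array, so bond formation should occur on the C7 face anti to O8, giving 6S,7S with the C8 silyloxy group and C14 equatorial. The step needs cis selectivity and this facial selectivity, secured by the closed transition state and by the fixed C5, C8 and C10 centres; the medium is not basic, so the epimerisable C5 and the δ-silyloxy group should survive.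

Step 18
Reactants: 25 cyclised hydroxy ester
Product: 26 O6-tert-butyldimethylsilyl ether of 25 (5S,6S,7R,8S,10R; the C7 label changes through CIP priorities only)
Conditions: TBSOTf, 2,6-lutidine, CH2Cl2, −78 → 0 °C
Reagents that add atoms: tert-butyldimethylsilyl trifluoromethanesulfonate, CC(C)(C)[Si](C)(C)OS(=O)(=O)C(F)(F)F
Why: The silyl triflate silylates even the hindered axial hydroxyl, which blocks lactonisation onto the neighbouring allyl ester and distinguishes O6 from O8.

Step 19
Reactants: 26 O6-TBS ether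
Product: 27 C8 alcohol (O6–TBS, O3–TBDPS, allyl ester; 5S,6S,7R,8S,10R)
Conditions: PPTS (cat.), MeOH/CH2Cl2, 0 °C → rt
Reagents that add atoms: none
Why: A secondary triethylsilyl ether is methanolysed by a mild acid catalyst far faster than a secondary TBS or a primary TBDPS ether (selective desilylation), which frees only O8.

**Side-chain acid (C1'–C5')**

Step 20
Reactants: 28 (R)-4-hydroxydihydrofuran-2(3H)-one ((R)-3-hydroxy-γ-butyrolactone)
Product: 31 (R)-4-hydroxy-3-methylidenedihydrofuran-2(3H)-one, via Mannich base 29 (not isolated), via methiodide 30 (not isolated)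
Conditions: LDA (2.2 equiv), THF, −78 °C; CH2=NMe2+ I−, −78 → 0 °C; then MeI, MeOH, rt; then aq NaHCO3/CH2Cl2, rt
Reagents that add atoms: dimethylmethylideneammonium iodide (Eschenmoser's salt), C=[N+](C)C.[I-]
Why: The alkoxide–enolate dianion of the β-hydroxy lactone is aminomethylated at the α-carbon (Mannich reaction), and quaternisation followed by base-induced elimination installs the methylene group without involving the carbinol centre C3'.

Step 21
Reactants: 31 (R)-4-hydroxy-3-methylidenedihydrofuran-2(3H)-one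
Product: 34 (R)-3,4-bis(tert-butyldimethylsilyloxy)-2-methylidenebutanoic acid, via lithium dihydroxy carboxylate 32 (not isolated), via tris-silyl compound 33 (not isolated)
Conditions: LiOH, THF/H2O, 0 °C; evaporate; TBSCl, imidazole, DMF, rt; then K2CO3 (cat.), MeOH/THF, 0 °C; pH 4 buffer
Reagents that add atoms: lithium hydroxide, [Li+].[OH-]; tert-butyl(chloro)dimethylsilane, CC(C)(C)[Si](C)(C)Cl
Why: Saponification opens the lactone, exhaustive silylation prevents relactonisation of the 4'-hydroxy acid, and the silyl ester alone is cleaved by mild methanolysis, which leaves the two silyl ethers.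

**Endgame**

Step 22
Reactants: 27 C8 alcohol; 34 side-chain acid
Product: 36 fully protected C8 ester (O6–TBS, O3–TBDPS, O3' and O4'–TBS, allyl ester; 5S,6S,7R,8S,10R,3'R), via Yamaguchi mixed anhydride 35 (not isolated)
Conditions: 34, 2,4,6-Cl3C6H2COCl, Et3N, toluene, rt; then 27, DMAP, rt
Reagents that add atoms: none
Why: Yamaguchi esterification through the aroyl mixed anhydride and DMAP acylates the single free, equatorial secondary hydroxyl O8 with the α-substituted acrylic acid without touching any stereocentre.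

Step 23
Reactants: 36 fully protected ester
Product: 37 allyl ester of the target (free O3, O6, O3', O4'; 5S,6S,7S,8S,10R,3'R)
Conditions: HF·pyridine, pyridine, THF, 0 °C → rt
Reagents that add atoms: none
Why: Buffered HF·pyridine removes the four silyl ethers (fluoride-mediated desilylation) under weakly acidic conditions in which the 4'-hydroxy ester and the 6-hydroxy allyl ester should not lactonise and no acyl migration is expected.

Step 24
Reactants: 37 allyl ester of the target
Product: 38 CNP0348657.7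
Conditions: Pd(PPh3)4 (5 mol%), PhSiH3, CH2Cl2, 0 °C → rt; MeOH/H2O
Reagents that add atoms: none
Why: Zerovalent palladium ionises the allyl ester to a π-allyl complex that phenylsilane reduces to propene (allyl transfer to a hydride donor), which frees the C12 acid under neutral conditions compatible with the acrylates and the free hydroxyls.

**Compound list**

1 | monomethyl itaconate (4-methoxy-2-methylidene-4-oxobutanoic acid) | C=C(CC(=O)OC)C(=O)O | starting material
2 | ethyl carbonic mixed anhydride of 1 | C=C(CC(=O)OC)C(=O)OC(=O)OCC | intermediate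
3 | methyl 3-(hydroxymethyl)but-3-enoate | C=C(CO)CC(=O)OC | intermediate
4 | methyl 3-{[(tert-butyldiphenylsilyl)oxy]methyl}but-3-enoate | C=C(CO[Si](c1ccccc1)(c1ccccc1)C(C)(C)C)CC(=O)OC | intermediate
5 | 3-{[(tert-butyldiphenylsilyl)oxy]methyl}but-3-enoic acid | C=C(CO[Si](c1ccccc1)(c1ccccc1)C(C)(C)C)CC(=O)O | intermediate
6 | (S)-glycidyl trityl ether | C1[C@H](O1)COC(c1ccccc1)(c1ccccc1)c1ccccc1 | starting material
7 | (S)-1-(trityloxy)pent-4-yn-2-ol | C#CC[C@H](O)COC(c1ccccc1)(c1ccccc1)c1ccccc1 | intermediate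
8 | (S)-pent-4-yne-1,2-diol | C#CC[C@H](O)CO | intermediate
9 | (S)-4,5-bis(triethylsilyloxy)pent-1-yne | C#CC[C@H](O[Si](CC)(CC)CC)CO[Si](CC)(CC)CC | intermediate
10 | [(1E,4S)-2-methyl-4,5-bis(triethylsilyloxy)pent-1-en-1-yl]dimethylalane | C[Al](C)/C=C(\C)C[C@H](O[Si](CC)(CC)CC)CO[Si](CC)(CC)CC | intermediate
11 | (2E,5S)-3-methyl-5,6-bis(triethylsilyloxy)hex-2-en-1-ol | OC/C=C(\C)C[C@H](O[Si](CC)(CC)CC)CO[Si](CC)(CC)CC | intermediate
12 | (2E,5S)-3-methyl-5,6-bis(triethylsilyloxy)hex-2-en-1-yl 3-{[(tert-butyldiphenylsilyl)oxy]methyl}but-3-enoate | C=C(CO[Si](c1ccccc1)(c1ccccc1)C(C)(C)C)CC(=O)OC/C=C(\C)C[C@H](O[Si](CC)(CC)CC)CO[Si](CC)(CC)CC | intermediate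
13 | E(O) boron ketene acetal of 12 (C4 cis to the allyloxy oxygen; boron bears the (S,S)-bis-sulfonamide ligand) | C=C(CO[Si](c1ccccc1)(c1ccccc1)C(C)(C)C)/C=C(\OC/C=C(\C)C[C@H](O[Si](CC)(CC)CC)CO[Si](CC)(CC)CC)OB1N(S(=O)(=O)c2cc(cc(c2)C(F)(F)F)C(F)(F)F)[C@@H](c2ccccc2)[C@H](c2ccccc2)N1S(=O)(=O)c1cc(cc(c1)C(F)(F)F)C(F)(F)F | intermediate
14 | (2S,3R,5S)-2-{3-[(tert-butyldiphenylsilyl)oxy]prop-1-en-2-yl}-3-ethenyl-3-methyl-5,6-bis(triethylsilyloxy)hexanoic acid (ring numbering 5S,8S,10R) | C=C[C@@]([C@H](C(=O)O)C(=C)CO[Si](c1ccccc1)(c1ccccc1)C(C)(C)C)(C)C[C@H](O[Si](CC)(CC)CC)CO[Si](CC)(CC)CC | intermediate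
15 | (2S,3R,5S)-2-{3-[(tert-butyldiphenylsilyl)oxy]prop-1-en-2-yl}-3-ethenyl-3-methyl-5,6-bis(triethylsilyloxy)hexan-1-ol | C=C[C@@]([C@H](CO)C(=C)CO[Si](c1ccccc1)(c1ccccc1)C(C)(C)C)(C)C[C@H](O[Si](CC)(CC)CC)CO[Si](CC)(CC)CC | intermediate
16 | 4-methoxybenzyl ether of 15 at O6 | C=C[C@@]([C@H](COCc1ccc(OC)cc1)C(=C)CO[Si](c1ccccc1)(c1ccccc1)C(C)(C)C)(C)C[C@H](O[Si](CC)(CC)CC)CO[Si](CC)(CC)CC | intermediate
17 | (2S,4R,5S)-4-ethenyl-6-(4-methoxybenzyloxy)-4-methyl-5-{3-[(tert-butyldiphenylsilyl)oxy]prop-1-en-2-yl}-2-(triethylsilyloxy)hexan-1-ol | C=C[C@@]([C@H](COCc1ccc(OC)cc1)C(=C)CO[Si](c1ccccc1)(c1ccccc1)C(C)(C)C)(C)C[C@H](O[Si](CC)(CC)CC)CO | intermediate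
18 | (2S,4R,5S)-4-ethenyl-6-(4-methoxybenzyloxy)-4-methyl-5-{3-[(tert-butyldiphenylsilyl)oxy]prop-1-en-2-yl}-2-(triethylsilyloxy)hexanal | C=C[C@@]([C@H](COCc1ccc(OC)cc1)C(=C)CO[Si](c1ccccc1)(c1ccccc1)C(C)(C)C)(C)C[C@H](O[Si](CC)(CC)CC)C=O | intermediate
19 | allyl acrylate | C=CCOC(=O)C=C | starting material
20 | allyl (4S,6R,7S)-6-ethenyl-3-hydroxy-8-(4-methoxybenzyloxy)-6-methyl-2-methylidene-7-{3-[(tert-butyldiphenylsilyl)oxy]prop-1-en-2-yl}-4-(triethylsilyloxy)octanoate, C3 epimers | C=C[C@@]([C@H](COCc1ccc(OC)cc1)C(=C)CO[Si](c1ccccc1)(c1ccccc1)C(C)(C)C)(C)C[C@H](O[Si](CC)(CC)CC)C(O)C(=C)C(=O)OCC=C | intermediate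
21 | allyl (2Z,4S,6R,7S)-2-(bromomethyl)-6-ethenyl-8-(4-methoxybenzyloxy)-6-methyl-7-{3-[(tert-butyldiphenylsilyl)oxy]prop-1-en-2-yl}-4-(triethylsilyloxy)oct-2-enoate | C=C[C@@]([C@H](COCc1ccc(OC)cc1)C(=C)CO[Si](c1ccccc1)(c1ccccc1)C(C)(C)C)(C)C[C@H](O[Si](CC)(CC)CC)/C=C(\CBr)C(=O)OCC=C | intermediate
22 | allyl (2Z,4S,6R,7S)-2-(bromomethyl)-6-ethenyl-8-hydroxy-6-methyl-7-{3-[(tert-butyldiphenylsilyl)oxy]prop-1-en-2-yl}-4-(triethylsilyloxy)oct-2-enoate | C=C[C@@]([C@H](CO)C(=C)CO[Si](c1ccccc1)(c1ccccc1)C(C)(C)C)(C)C[C@H](O[Si](CC)(CC)CC)/C=C(\CBr)C(=O)OCC=C | intermediate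
23 | allyl (2Z,4S,6R,7S)-2-(bromomethyl)-6-ethenyl-6-methyl-8-oxo-7-{3-[(tert-butyldiphenylsilyl)oxy]prop-1-en-2-yl}-4-(triethylsilyloxy)oct-2-enoate | C=C[C@@]([C@H](C=O)C(=C)CO[Si](c1ccccc1)(c1ccccc1)C(C)(C)C)(C)C[C@H](O[Si](CC)(CC)CC)/C=C(\CBr)C(=O)OCC=C | intermediate
24 | allylchromium dichloride from 23 (CrCl2 on C13, trivalent chromium, C8 cis to CH2Cr) | C=C[C@@]([C@H](C=O)C(=C)CO[Si](c1ccccc1)(c1ccccc1)C(C)(C)C)(C)C[C@H](O[Si](CC)(CC)CC)/C=C(\C[Cr](Cl)Cl)C(=O)OCC=C | intermediate
25 | allyl 2-[(5S,6S,7S,8S,10R)-cyclohexyl]acrylate with 6-hydroxy, 8-triethylsilyloxy, 10-methyl, 10-vinyl and 5-{3-[(tert-butyldiphenylsilyl)oxy]prop-1-en-2-yl} (ring numbering) | C=C[C@@]1(C)C[C@H](O[Si](CC)(CC)CC)[C@@H](C(=C)C(=O)OCC=C)[C@@H](O)[C@@H]1C(=C)CO[Si](c2ccccc2)(c2ccccc2)C(C)(C)C | intermediate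
26 | O6-tert-butyldimethylsilyl ether of 25 (5S,6S,7R,8S,10R) | C=C[C@@]1(C)C[C@H](O[Si](CC)(CC)CC)[C@@H](C(=C)C(=O)OCC=C)[C@@H](O[Si](C)(C)C(C)(C)C)[C@@H]1C(=C)CO[Si](c2ccccc2)(c2ccccc2)C(C)(C)C | intermediate
27 | 8-hydroxy compound from 26 (5S,6S,7R,8S,10R) | C=C[C@@]1(C)C[C@H](O)[C@@H](C(=C)C(=O)OCC=C)[C@@H](O[Si](C)(C)C(C)(C)C)[C@@H]1C(=C)CO[Si](c2ccccc2)(c2ccccc2)C(C)(C)C | intermediate
28 | (R)-4-hydroxydihydrofuran-2(3H)-one | O=C1C[C@@H](O)CO1 | starting material
29 | (3R,4R)-3-[(dimethylamino)methyl]-4-hydroxydihydrofuran-2(3H)-one (trans) | O=C1OC[C@H](O)[C@H]1CN(C)C | intermediate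
30 | trimethylammonium iodide of 29 | O=C1OC[C@H](O)[C@H]1C[N+](C)(C)C.[I-] | intermediate
31 | (R)-4-hydroxy-3-methylidenedihydrofuran-2(3H)-one | C=C1[C@@H](O)COC1=O | intermediate
32 | lithium (R)-3,4-dihydroxy-2-methylidenebutanoate | [Li+].[O-]C(=O)C(=C)[C@@H](O)CO | intermediate
33 | tert-butyldimethylsilyl (R)-3,4-bis(tert-butyldimethylsilyloxy)-2-methylidenebutanoate | C=C([C@@H](O[Si](C)(C)C(C)(C)C)CO[Si](C)(C)C(C)(C)C)C(=O)O[Si](C)(C)C(C)(C)C | intermediate
34 | (R)-3,4-bis(tert-butyldimethylsilyloxy)-2-methylidenebutanoic acid | OC(=O)C(=C)[C@@H](O[Si](C)(C)C(C)(C)C)CO[Si](C)(C)C(C)(C)C | intermediate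
35 | mixed anhydride of 34 with 2,4,6-trichlorobenzoic acid | C=C([C@@H](O[Si](C)(C)C(C)(C)C)CO[Si](C)(C)C(C)(C)C)C(=O)OC(=O)c1c(Cl)cc(Cl)cc1Cl | intermediate
36 | O8 ester of 27 with 34 (5S,6S,7R,8S,10R,3'R) | C=C[C@@]1(C)C[C@H](OC(=O)C(=C)[C@@H](O[Si](C)(C)C(C)(C)C)CO[Si](C)(C)C(C)(C)C)[C@@H](C(=C)C(=O)OCC=C)[C@@H](O[Si](C)(C)C(C)(C)C)[C@@H]1C(=C)CO[Si](c2ccccc2)(c2ccccc2)C(C)(C)C | intermediate
37 | allyl ester of the target (5S,6S,7S,8S,10R,3'R) | C=C[C@@]1(C)C[C@H](OC(=O)C(=C)[C@@H](O)CO)[C@@H](C(=C)C(=O)OCC=C)[C@@H](O)[C@@H]1C(=C)CO | intermediate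
38 | CNP0348657.7 (5S,6S,7S,8S,10R,3'R) | C=C[C@@]1(C)C[C@H](OC(=O)C(=C)[C@@H](O)CO)[C@@H](C(=C)C(=O)O)[C@@H](O)[C@@H]1C(=C)CO | target

**Count and risks**

Total: 24 steps. Longest linear sequence: 19 steps (steps 4–19 and 22–24); steps 1–3 and 20–21 are side branches.

Steps most likely to fail:

1. Step 9. The boron ligand may give incomplete facial control, the dienolate may form with Z(O) geometry (wrong relative configuration at C5/C10), or the Lewis-acidic bromoborane may attack a silyl ether. Fallback: ester 12 is rearranged under classical lithium-enolate conditions (LDA, THF, −78 °C; Me3SiCl/Et3N; warm to rt), which give the kinetic E(O) trimethylsilyl ketene acetal F1. Its chair rearrangement has no facial bias and, after hydrolysis of the silyl ester, gives 14 together with the (5R,8S,10S)-diastereomeric acid F2. Both have the required relative C5/C10 configuration and differ through C8, so they are separated by chromatography (if necessary after reduction, as the alcohols), and the route continues from 14.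

2. Step 17. The allylchromium may be lost by elimination of the C8 silyloxy group or by protonation, the ring may close with poor cis or facial selectivity, or the product may lactonise on work-up. Fallback: the allylation is run with an isolable allylboron reagent instead of a reducing metal. Adduct 20 is acetylated (Ac2O, DMAP, pyridine) to the acetate F3; SN2' borylation (B2pin2, CuCl, LiCl, KOAc, DMF) gives the (E)-allylboronate F4 with C8 cis to the CH2–B carbon; DDQ gives the C6 alcohol F5 and Dess–Martin periodinane the aldehyde F6. F6 cyclises on warming or with catalytic Sc(OTf)3 by intramolecular allylboration through the same closed chair to the O6 borate F7, and aqueous work-up returns 25.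

3. Step 13. The amine-catalysed addition may be slow enough for C8 to epimerise or for the acrylate to polymerise. Fallback: the acrylate α-carbanion is made stoichiometrically. Allyl propiolate is hydroaluminated (i-Bu2AlH, N-methylmorpholine N-oxide, THF, 0 °C) to the α-aluminoacrylate F8, which adds to aldehyde 18 within hours at 0 °C and gives the same adduct 20 after work-up.

**Further compounds**

F1 | step 9 | E(O) trimethylsilyl ketene acetal of 12 | C=C(CO[Si](c1ccccc1)(c1ccccc1)C(C)(C)C)/C=C(\OC/C=C(\C)C[C@H](O[Si](CC)(CC)CC)CO[Si](CC)(CC)CC)O[Si](C)(C)C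
F2 | step 9 | (5R,8S,10S)-diastereomer of acid 14 | C=C[C@]([C@@H](C(=O)O)C(=C)CO[Si](c1ccccc1)(c1ccccc1)C(C)(C)C)(C)C[C@H](O[Si](CC)(CC)CC)CO[Si](CC)(CC)CC
F3 | step 17 | C7 acetate of adduct 20 | C=C[C@@]([C@H](COCc1ccc(OC)cc1)C(=C)CO[Si](c1ccccc1)(c1ccccc1)C(C)(C)C)(C)C[C@H](O[Si](CC)(CC)CC)C(OC(C)=O)C(=C)C(=O)OCC=C
F4 | step 17 | (E)-allylboronate with O6 4-methoxybenzyl ether (pinacolboryl on C13) | C=C[C@@]([C@H](COCc1ccc(OC)cc1)C(=C)CO[Si](c1ccccc1)(c1ccccc1)C(C)(C)C)(C)C[C@H](O[Si](CC)(CC)CC)/C=C(\CB1OC(C)(C)C(C)(C)O1)C(=O)OCC=C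
F5 | step 17 | C6 alcohol of the allylboronate | C=C[C@@]([C@H](CO)C(=C)CO[Si](c1ccccc1)(c1ccccc1)C(C)(C)C)(C)C[C@H](O[Si](CC)(CC)CC)/C=C(\CB1OC(C)(C)C(C)(C)O1)C(=O)OCC=C
F6 | step 17 | C6 aldehyde of the allylboronate | C=C[C@@]([C@H](C=O)C(=C)CO[Si](c1ccccc1)(c1ccccc1)C(C)(C)C)(C)C[C@H](O[Si](CC)(CC)CC)/C=C(\CB1OC(C)(C)C(C)(C)O1)C(=O)OCC=C
F7 | step 17 | O6 pinacol borate of 25 | C=C[C@@]1(C)C[C@H](O[Si](CC)(CC)CC)[C@@H](C(=C)C(=O)OCC=C)[C@@H](OB2OC(C)(C)C(C)(C)O2)[C@@H]1C(=C)CO[Si](c2ccccc2)(c2ccccc2)C(C)(C)C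
F8 | step 13 | allyl 2-(diisobutylalumanyl)prop-2-enoate | C=C(C(=O)OCC=C)[Al](CC(C)C)CC(C)C
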